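**Retrosynthetic overview**
1. Target 12 ⇐ 11: hydrolysis of the dioxolane that masks the C1 carbonyl (last step, no stereocenter touched).
2. 11 ⇐ 9: CBS reduction of the ketone sets C4 (R), cis to the side chain.
3. 9 ⇐ enone ketal 3 + geranylgeranyl bromide 6: Enders SAMP-hydrazone α'-alkylation forms the ring–chain bond and sets C5 (R).
4. 3 ⇐ 1: thermodynamic silyl enol ether, then Saegusa dehydrogenation.
5. No ring is formed: the carbocycle is bought as ketal 1 (spiro C8 = target C4, spiro C9 = target C5).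

Assumption: racemic 7-methyl-1,4-dioxaspiro[4.5]decan-8-one, SAMP and all-E geranylgeranyl bromide are taken as catalogue compounds.

**Route**

Step 1
Reactants: 1 7-methyl-1,4-dioxaspiro[4.5]decan-8-one (racemic)
Product: 2 trimethyl[(7-methyl-1,4-dioxaspiro[4.5]dec-7-en-8-yl)oxy]silane
Conditions: Me3SiCl, NaI, Et3N, MeCN, rt; pentane extraction, crude used
Reagents that add atoms: chlorotrimethylsilane, C[Si](C)(C)Cl
Why: Equilibrating silylation (Me3SiI made in the flask, with Et3N) gives the thermodynamic, more substituted silyl enol ether, which directs the coming dehydrogenation to the methyl-bearing side and erases the racemic center of 1.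

Step 2
Reactants: 2 trimethyl[(7-methyl-1,4-dioxaspiro[4.5]dec-7-en-8-yl)oxy]silane
Product: 3 7-methyl-1,4-dioxaspiro[4.5]dec-6-en-8-one
Conditions: Pd(OAc)2 (10 mol %), O2 (1 atm), DMSO, rt
Reagents that add atoms: none
Why: Saegusa–Ito oxidation (aerobic variant): the divalent palladium enolate formed from the silyl enol ether undergoes β-hydride elimination into the ring to give the 2-methyl enone, and the ketal is inert.

Step 3
Reactants: 3 7-methyl-1,4-dioxaspiro[4.5]dec-6-en-8-one; 4 SAMP, (2S)-2-(methoxymethyl)pyrrolidin-1-amine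
Product: 5 (2S)-2-(methoxymethyl)-N-(7-methyl-1,4-dioxaspiro[4.5]dec-6-en-8-ylidene)pyrrolidin-1-amine (C=N isomer mixture)
Conditions: 4 (1.2 equiv), pyridinium p-toluenesulfonate (5 mol %), cyclohexane, reflux, Dean–Stark
Reagents that add atoms: none
Why: Acid-catalysed condensation gives the Enders SAMP hydrazone; the ketal survives because its oxocarbenium ion would be conjugated to the electron-poor enone/azadiene, and a 1,1-disubstituted hydrazine cannot form a pyrazoline.

Step 4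
Reactants: 5 the SAMP hydrazone of 3; 6 (2E,6E,10E)-1-bromo-3,7,11,15-tetramethylhexadeca-2,6,10,14-tetraene (geranylgeranyl bromide)
Product: 8 (2S)-2-(methoxymethyl)-N-{(9R)-7-methyl-9-[(2E,6E,10E)-3,7,11,15-tetramethylhexadeca-2,6,10,14-tetraen-1-yl]-1,4-dioxaspiro[4.5]dec-6-en-8-ylidene}pyrrolidin-1-amine, via lithium azaenolate 7 (not isolated)
Conditions: LDA (LiN(iPr)2, 1.1 equiv), THF, 0 °C, 4 h; then 6 (1.1 equiv), −100 °C to −20 °C
Reagents that add atoms: none
Why: Enders SAMP-hydrazone alkylation: LDA removes the only acidic proton (α'-CH2), and the chelated E(C=C),Z(C–N) azaenolate takes the primary allylic bromide by SN2 on the face left open by the methoxymethyl arm, which for SAMP gives 9R (the future 5R) with the alkene geometry untouched.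

Step 5
Reactants: 8 the alkylated SAMP hydrazone
Product: 9 (9R)-7-methyl-9-[(2E,6E,10E)-3,7,11,15-tetramethylhexadeca-2,6,10,14-tetraen-1-yl]-1,4-dioxaspiro[4.5]dec-6-en-8-one
Conditions: sat. aq. oxalic acid, Et2O, rt, vigorous stirring
Reagents that add atoms: water, O
Why: Mild two-phase hydrazone hydrolysis frees the ketone without epimerising the α'-center, while the deactivated enone ketal and the trisubstituted alkenes do not react.

Step 6
Reactants: 9 the (9R)-ketone
Product: 11 (8R,9R)-7-methyl-9-[(2E,6E,10E)-3,7,11,15-tetramethylhexadeca-2,6,10,14-tetraen-1-yl]-1,4-dioxaspiro[4.5]dec-6-en-8-ol, via catechol borate ester 10 (not isolated)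
Conditions: (S)-1-methyl-3,3-diphenyltetrahydro-1H,3H-pyrrolo[1,2-c][1,3,2]oxazaborole ((S)-Me-CBS, 0.3 equiv), catecholborane (2 equiv), toluene, −78 °C; then MeOH, water
Reagents that add atoms: none
Why: Corey–Bakshi–Shibata reduction: with the α-methylvinyl arm as the large group the (S)-catalyst gives the 8R carbinol, and this hydride face is also anti to the C9 chain (matched), so the cis (8R,9R) alcohol forms, while catecholborane at −78 °C reduces only C=O and the trans alcohol from any 9S ketone is removed on silica.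

Step 7
Reactants: 11 the cis allylic alcohol ketal
Product: 12 (4R,5R)-4-hydroxy-3-methyl-5-[(2E,6E,10E)-3,7,11,15-tetramethylhexadeca-2,6,10,14-tetraen-1-yl]cyclohex-2-en-1-one
Conditions: 0.5 M aq. HCl–THF (1:4), 0 °C to rt
Reagents that add atoms: water, O
Why: Acid hydrolysis of the now allylic, activated dioxolane unmasks the conjugated ketone; C5 is β and C4 is γ to it, so neither center can epimerise, and dilute acid leaves the polyene alone.

**Compound list**
1 | 7-methyl-1,4-dioxaspiro[4.5]decan-8-one (racemic) | CC1CC2(CCC1=O)OCCO2 | starting material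
2 | trimethyl[(7-methyl-1,4-dioxaspiro[4.5]dec-7-en-8-yl)oxy]silane | CC1=C(O[Si](C)(C)C)CCC2(C1)OCCO2 | intermediate
3 | 7-methyl-1,4-dioxaspiro[4.5]dec-6-en-8-one | CC1=CC2(CCC1=O)OCCO2 | intermediate
4 | SAMP, (2S)-2-(methoxymethyl)pyrrolidin-1-amine | COC[C@@H]1CCCN1N | starting material
5 | (2S)-2-(methoxymethyl)-N-(7-methyl-1,4-dioxaspiro[4.5]dec-6-en-8-ylidene)pyrrolidin-1-amine | COC[C@@H]1CCCN1N=C1CCC2(C=C1C)OCCO2 | intermediate
6 | (2E,6E,10E)-1-bromo-3,7,11,15-tetramethylhexadeca-2,6,10,14-tetraene | CC(C)=CCC/C(C)=C/CC/C(C)=C/CC/C(C)=C/CBr | starting material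
7 | lithium [(2S)-2-(methoxymethyl)pyrrolidin-1-yl](7-methyl-1,4-dioxaspiro[4.5]deca-6,8-dien-8-yl)azanide (azaenolate of 5) | COC[C@@H]1CCCN1N([Li])C1=CCC2(C=C1C)OCCO2 | intermediate (not isolated)
8 | (2S)-2-(methoxymethyl)-N-{(9R)-7-methyl-9-[(2E,6E,10E)-3,7,11,15-tetramethylhexadeca-2,6,10,14-tetraen-1-yl]-1,4-dioxaspiro[4.5]dec-6-en-8-ylidene}pyrrolidin-1-amine | CC(C)=CCC/C(C)=C/CC/C(C)=C/CC/C(C)=C/C[C@@H]1CC2(OCCO2)C=C(C)C1=NN1CCC[C@H]1COC | intermediate
9 | (9R)-7-methyl-9-[(2E,6E,10E)-3,7,11,15-tetramethylhexadeca-2,6,10,14-tetraen-1-yl]-1,4-dioxaspiro[4.5]dec-6-en-8-one | CC(C)=CCC/C(C)=C/CC/C(C)=C/CC/C(C)=C/C[C@@H]1CC2(OCCO2)C=C(C)C1=O | intermediate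
10 | 2-{[(8R,9R)-7-methyl-9-[(2E,6E,10E)-3,7,11,15-tetramethylhexadeca-2,6,10,14-tetraen-1-yl]-1,4-dioxaspiro[4.5]dec-6-en-8-yl]oxy}-1,3,2-benzodioxaborole | CC(C)=CCC/C(C)=C/CC/C(C)=C/CC/C(C)=C/C[C@@H]1CC2(OCCO2)C=C(C)[C@@H]1OB1Oc2ccccc2O1 | intermediate (not isolated)
11 | (8R,9R)-7-methyl-9-[(2E,6E,10E)-3,7,11,15-tetramethylhexadeca-2,6,10,14-tetraen-1-yl]-1,4-dioxaspiro[4.5]dec-6-en-8-ol | CC(C)=CCC/C(C)=C/CC/C(C)=C/CC/C(C)=C/C[C@@H]1CC2(OCCO2)C=C(C)[C@@H]1O | intermediate
12 | (4R,5R)-4-hydroxy-3-methyl-5-[(2E,6E,10E)-3,7,11,15-tetramethylhexadeca-2,6,10,14-tetraen-1-yl]cyclohex-2-en-1-one | CC(C)=CCC/C(C)=C/CC/C(C)=C/CC/C(C)=C/C[C@@H]1CC(=O)C=C(C)[C@@H]1O | target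

**Totals**
Total step count: 7. Longest linear sequence: 7 steps (1 to 12).

**Three steps most likely to fail**

Step 4 (alkylation of a cross-conjugated enone azaenolate; low conversion or low selectivity). The fallback sets out from 3 and comes back at 11, without the auxiliary. LDA (THF, −78 °C) turns 3 into the lithium dienolate F1, which is alkylated with 6 to the racemic ketone F2. F2 is reduced as in step 6, where the catalyst sets 8R on both enantiomers. The 9R half goes through 10 to 11. The 9S half goes through the epimeric borate ester F3 to the trans alcohol F4, which is removed on silica. This saves two steps, gives at most half the material, and the ee of 11 must be checked (Mosher ester).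

Step 5 (slow hydrolysis of the conjugated hydrazone; long acid contact risks epimerisation at C9 or ketal loss followed by aromatisation). The fallback sets out from 8 and comes back at 9, changing the activation from protonation to N-alkylation. MeI (neat, 60 °C) quaternises the pyrrolidine nitrogen to give the hydrazonium iodide F5. F5 is hydrolysed within minutes in 1 M aq. HCl/pentane at 0 °C to 9.

Step 6 (the branched α' carbon may erode catalyst control, giving the 8-epimer). The fallback sets out from 9 and comes back at 11, accepting the substrate's own preference and inverting. Luche reduction (NaBH4, CeCl3·7H2O, MeOH, −78 °C; axial attack) gives the trans alcohol F6. Mitsunobu reaction (4-nitrobenzoic acid, PPh3, DIAD, toluene, 0 °C) inverts C8 to the cis 4-nitrobenzoate F7. K2CO3 in MeOH cleaves F7 to 11.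

**Further compounds**
F1 | step 4 | lithium 7-methyl-1,4-dioxaspiro[4.5]deca-6,8-dien-8-olate | CC1=CC2(CC=C1O[Li])OCCO2
F2 | step 4 | racemic 7-methyl-9-[(2E,6E,10E)-3,7,11,15-tetramethylhexadeca-2,6,10,14-tetraen-1-yl]-1,4-dioxaspiro[4.5]dec-6-en-8-one | CC(C)=CCC/C(C)=C/CC/C(C)=C/CC/C(C)=C/CC1CC2(OCCO2)C=C(C)C1=O
F3 | step 4 | 2-{[(8R,9S)-7-methyl-9-[(2E,6E,10E)-3,7,11,15-tetramethylhexadeca-2,6,10,14-tetraen-1-yl]-1,4-dioxaspiro[4.5]dec-6-en-8-yl]oxy}-1,3,2-benzodioxaborole | CC(C)=CCC/C(C)=C/CC/C(C)=C/CC/C(C)=C/C[C@H]1CC2(OCCO2)C=C(C)[C@@H]1OB1Oc2ccccc2O1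
F4 | step 4 | (8R,9S)-7-methyl-9-[(2E,6E,10E)-3,7,11,15-tetramethylhexadeca-2,6,10,14-tetraen-1-yl]-1,4-dioxaspiro[4.5]dec-6-en-8-ol (trans) | CC(C)=CCC/C(C)=C/CC/C(C)=C/CC/C(C)=C/C[C@H]1CC2(OCCO2)C=C(C)[C@@H]1O
F5 | step 5 | (2S)-2-(methoxymethyl)-1-methyl-1-({(9R)-7-methyl-9-[(2E,6E,10E)-3,7,11,15-tetramethylhexadeca-2,6,10,14-tetraen-1-yl]-1,4-dioxaspiro[4.5]dec-6-en-8-ylidene}amino)pyrrolidinium iodide | CC(C)=CCC/C(C)=C/CC/C(C)=C/CC/C(C)=C/C[C@@H]1CC2(OCCO2)C=C(C)C1=N[N+]1(C)CCC[C@H]1COC.[I-]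
F6 | step 6 | (8S,9R)-7-methyl-9-[(2E,6E,10E)-3,7,11,15-tetramethylhexadeca-2,6,10,14-tetraen-1-yl]-1,4-dioxaspiro[4.5]dec-6-en-8-ol (trans) | CC(C)=CCC/C(C)=C/CC/C(C)=C/CC/C(C)=C/C[C@@H]1CC2(OCCO2)C=C(C)[C@H]1O
F7 | step 6 | (8R,9R)-7-methyl-9-[(2E,6E,10E)-3,7,11,15-tetramethylhexadeca-2,6,10,14-tetraen-1-yl]-1,4-dioxaspiro[4.5]dec-6-en-8-yl 4-nitrobenzoate | CC(C)=CCC/C(C)=C/CC/C(C)=C/CC/C(C)=C/C[C@@H]1CC2(OCCO2)C=C(C)[C@@H]1OC(=O)c1ccc(cc1)[N+](=O)[O-]
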